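**Plan**

1. Numbering: ring A is C1 (bears butanoyl), C2 (C–OH), C3 (quaternary, methyl and prenyl), C4 (C–OH), C5 (bears the CH2 bridge), C6 (C=O); ring B is the arene.
2. Cuts, in retrosynthetic order: both C–C bonds of the CH2 bridge (ring A C5–CH2 and CH2–ring B), then ring A C1–C6, the C1–butanoyl bond, C4–C5, and last C2–C3.
3. Feature: C3 of ring A is a quaternary carbon between the oxygen-bearing ring carbons C2 and C4, the centre of a 2,2-disubstituted 1,3-dicarbonyl unit. That is the pattern an acyl shift delivers from an α,β-epoxy ketone whose β-carbon carries the methyl and prenyl groups.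
4. Forward: enyne, E-allylic alcohol, epoxy methyl ketone, acyl shift to a keto aldehyde holding C1–C4, acetate adds C5 and C6, butanoyl goes onto C1, and ring A (the only ring formed) closes last at C1–C6. Ring B, made from 5-methoxyresorcinol by acylation and aminomethylation, is then joined to C5.
5. Stereochemistry: the single stereocentre C3 is set as an epoxide carbon by tartrate-controlled epoxidation and carried over with inversion in the acyl shift; the two carbonyl arms on C3 stay different from then on.

Key step: step 7

Remark on the chemistry: ring A and its open-chain precursors equilibrate between enol tautomers; each is written in one tautomer (ring A as in the target SMILES) and the CIP descriptors refer to that tautomer.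

**Route**

Step 1
Reactants: 1 prenyl bromide (1-bromo-3-methylbut-2-ene); 2 ethynylmagnesium bromide
Product: 3 5-methylhex-4-en-1-yne
Conditions: 2 (1.5 equiv), CuCl (5 mol%), THF, 0 °C → 45 °C; product kept cold (volatile)
Reagents that add atoms: none
Why: Copper-catalysed coupling of an alkynyl Grignard reagent with an allylic bromide at the unhindered primary carbon should give the skipped 1,4-enyne, and the excess of 2 limits double alkylation.

Step 2
Reactants: 3 5-methylhex-4-en-1-yne
Product: 6 (2E)-3,6-dimethylhepta-2,5-dien-1-ol, via alkenyldimethylalane 4 (not isolated), via lithium alkenylaluminate 5 (not isolated)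
Conditions: AlMe3 (2 equiv), Cp2ZrCl2 (25 mol%), CH2Cl2, 0 °C → rt; volatiles removed; n-BuLi (1 equiv), hexane, 0 °C; (CH2O)n, THF, rt; cold 1 M HCl
Reagents that add atoms: trimethylaluminium C[Al](C)C; formaldehyde (from paraformaldehyde) C=O; n-butyllithium [Li]CCCC (its atoms are found in 5 only)
Why: Negishi zirconium-catalysed methylalumination adds methyl and aluminium syn across the terminal alkyne with aluminium at the terminus, and the derived aluminate is hydroxymethylated with retention, which fixes the E geometry of the trisubstituted alkene.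

Step 3
Reactants: 6 (2E)-3,6-dimethylhepta-2,5-dien-1-ol
Product: 7 [(2S,3S)-3-methyl-3-(3-methylbut-2-en-1-yl)oxiran-2-yl]methanol
Conditions: Ti(OiPr)4 (10 mol%), L-(+)-diethyl tartrate (12 mol%), t-BuOOH (2 equiv), 4 Å molecular sieves, CH2Cl2, −20 °C
Reagents that add atoms: tert-butyl hydroperoxide CC(C)(C)OO
Why: Sharpless asymmetric epoxidation with L-(+)-diethyl tartrate should epoxidise the allylic alkene from the face that gives the (2S,3S)-epoxide (the sense known for geraniol), which sets oxirane C3, while the prenyl alkene has no allylic hydroxyl and is left alone.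

Step 4
Reactants: 7 [(2S,3S)-3-methyl-3-(3-methylbut-2-en-1-yl)oxiran-2-yl]methanol
Product: 8 (2R,3S)-3-methyl-3-(3-methylbut-2-en-1-yl)oxirane-2-carbaldehyde
Conditions: Dess–Martin periodinane, pyridine, CH2Cl2, 0 °C → rt
Reagents that add atoms: none
Why: Dess–Martin oxidation of a primary 2,3-epoxy alcohol under buffered conditions should give the epoxy aldehyde without opening the epoxide or touching the alkene.

Step 5
Reactants: 8 (2R,3S)-3-methyl-3-(3-methylbut-2-en-1-yl)oxirane-2-carbaldehyde
Product: 9 1-[(2S,3S)-3-methyl-3-(3-methylbut-2-en-1-yl)oxiran-2-yl]ethan-1-ol (both carbinol epimers)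
Conditions: MeMgBr (1.2 equiv), THF, −78 °C; aq. NH4Cl
Reagents that add atoms: methylmagnesium bromide C[Mg]Br
Why: Grignard addition to the aldehyde is much faster than epoxide opening at −78 °C, and the carbinol epimer mixture converges in step 6.

Step 6
Reactants: 9 1-[(2S,3S)-3-methyl-3-(3-methylbut-2-en-1-yl)oxiran-2-yl]ethan-1-ol
Product: 10 1-[(2R,3S)-3-methyl-3-(3-methylbut-2-en-1-yl)oxiran-2-yl]ethan-1-one
Conditions: Dess–Martin periodinane, pyridine, CH2Cl2, 0 °C → rt
Reagents that add atoms: none
Why: Dess–Martin oxidation converts both carbinol epimers into one α,β-epoxy ketone and does not affect oxirane C3.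

Step 7
Reactants: 10 1-[(2R,3S)-3-methyl-3-(3-methylbut-2-en-1-yl)oxiran-2-yl]ethan-1-one
Product: 11 (2R)-2-acetyl-2,5-dimethylhex-4-enal
Conditions: BF3·OEt2 (0.5 equiv), CH2Cl2, −78 °C; Et3N then H2O at −78 °C; used at once
Reagents that add atoms: none
Why: BF3 coordinates the epoxide oxygen, the C–O bond at the tertiary oxirane carbon C3 lengthens, and the acetyl group on oxirane C2 shifts to C3 on the face anti to the departing oxygen in a concerted semipinacol process that leaves C2 as the aldehyde. The closest known reaction type is the Lewis-acid-promoted 1,2-acyl shift of α,β-epoxy ketones to 2,2-disubstituted 1,3-dicarbonyl compounds, which is stereospecific with inversion at the migration terminus. No ring closes. The new quaternary centre, the future C3 of ring A, is controlled only by the configuration of oxirane C3 from step 3, which is inverted; the configuration at oxirane C2 does not matter because that carbon ends as a trigonal aldehyde carbon. The step needs acyl migration in preference to hydride shift, fluorohydrin formation or capture of the cationic terminus by the prenyl alkene. The dialkyl-substituted terminus directs C–O cleavage to C3, the carbonyl group disfavours charge at C2 and is the best migrating group there, and the low temperature with a cold basic quench should keep the non-enolisable but deformylation-prone keto aldehyde intact.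

Step 8
Reactants: 11 (2R)-2-acetyl-2,5-dimethylhex-4-enal; 12 methyl acetate
Product: 14 methyl (4R)-4-acetyl-3-hydroxy-4,7-dimethyloct-6-enoate (both C3 epimers), via lithium enolate 13 (not isolated)
Conditions: LiN(iPr)2 (1.1 equiv), 12 (1.1 equiv), THF, −78 °C; then 11, −78 °C; aq. NH4Cl at −78 °C
Reagents that add atoms: none
Why: Crossed aldol addition of a preformed ester lithium enolate goes to the aldehyde, which is far more electrophilic than the hindered methyl ketone, and the cold quench avoids retro-aldol cleavage; the new carbinol centre disappears in step 9.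

Step 9
Reactants: 14 methyl (4R)-4-acetyl-3-hydroxy-4,7-dimethyloct-6-enoate
Product: 15 methyl (4S)-4-acetyl-4,7-dimethyl-3-oxooct-6-enoate
Conditions: Dess–Martin periodinane, CH2Cl2, 0 °C → rt
Reagents that add atoms: none
Why: Dess–Martin oxidation of a β-hydroxy ester gives the β-keto ester under neutral conditions that spare the alkene and the non-enolisable 1,3-diketone (the descriptor changes only because the CIP priorities change).

Step 10
Reactants: 15 methyl (4S)-4-acetyl-4,7-dimethyl-3-oxooct-6-enoate; 16 N-methoxy-N-methylbutanamide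
Product: 19 methyl (4S)-4-methyl-4-(3-methylbut-2-en-1-yl)-3,5,7-trioxodecanoate, via dilithium dienolate 17 (not isolated), via dilithium hemiaminal adduct 18 (not isolated)
Conditions: LiN(iPr)2 (2.2 equiv), THF, −78 °C; 16 (1.2 equiv), −78 → 0 °C; aq. NH4Cl; crude product taken on
Reagents that add atoms: none
Why: In this dianion acylation the first equivalent of base turns the β-keto ester into its enolate and so switches off the ester as an electrophile, the second forms the terminal methyl ketone enolate, and that more reactive site is C-acylated by the Weinreb amide through a chelated tetrahedral adduct that collapses only on work-up.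

Step 11
Reactants: 19 methyl (4S)-4-methyl-4-(3-methylbut-2-en-1-yl)-3,5,7-trioxodecanoate
Product: 20 (4R)-2-butanoyl-3,5-dihydroxy-4-methyl-4-(3-methylbut-2-en-1-yl)cyclohexa-2,5-dien-1-one
Conditions: NaOMe (3 equiv), MeOH, rt → 60 °C; 1 M HCl at 0 °C
Reagents that add atoms: none
Why: In this Dieckmann (intramolecular Claisen) condensation the diketone enolate carbon C1 attacks the ester carbon C6 in a 6-exo-trig closure; under equilibrating methoxide the aldol and O-acylation modes are reversible while the strongly acidic 2-acyl trione is drained as its enolate, and C3 is not touched.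

Step 12
Reactants: 21 5-methoxyresorcinol (5-methoxybenzene-1,3-diol); 22 butanoyl chloride
Product: 23 1-(2,4-dihydroxy-6-methoxyphenyl)butan-1-one
Conditions: AlCl3 (3 equiv), PhNO2/CH2Cl2, 0 °C → rt; ice/1 M HCl; chromatography
Reagents that add atoms: none
Why: Friedel–Crafts acylation of the electron-rich arene is expected mainly at C4/C6 (two equivalent positions, each ortho to one hydroxyl and para to the other), which gives the ketone flanked by OH and OMe; the symmetrical C2-acylated isomer is separable.

Step 13
Reactants: 23 1-(2,4-dihydroxy-6-methoxyphenyl)butan-1-one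
Product: 24 1-{3-[(dimethylamino)methyl]-2,4-dihydroxy-6-methoxyphenyl}butan-1-one
Conditions: 37% aq. CH2O (1.0 equiv), 40% aq. Me2NH (1.1 equiv), EtOH, 0 °C → rt
Reagents that add atoms: formaldehyde C=O; dimethylamine CNC
Why: The Mannich reaction goes ortho to the free 4-OH, and C3, the enolic carbon between the two hydroxyls of the chelated ring, is the expected site; the regioisomer is secured by purification at this early stage.

Step 14
Reactants: 20 (4R)-2-butanoyl-3,5-dihydroxy-4-methyl-4-(3-methylbut-2-en-1-yl)cyclohexa-2,5-dien-1-one; 24 1-{3-[(dimethylamino)methyl]-2,4-dihydroxy-6-methoxyphenyl}butan-1-one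
Product: 26 (4R)-2-butanoyl-6-[(3-butanoyl-2,6-dihydroxy-4-methoxyphenyl)methyl]-3,5-dihydroxy-4-methyl-4-(3-methylbut-2-en-1-yl)cyclohexa-2,5-dien-1-one (CNP0285707.1), via o-quinone methide 25 (not isolated)
Conditions: 20 (1 equiv), 24 (1.1 equiv), 1,4-dioxane, 90 °C, N2 sweep
Reagents that add atoms: none
Why: On heating, the ortho-hydroxybenzylamine loses dimethylamine to give o-quinone methide 25, and the enol carbon C5 of 20, the only unsubstituted nucleophilic carbon of ring A, adds to its methylidene carbon (Mannich-base alkylation of a cyclic 1,3-dicarbonyl compound) with rearomatisation of ring B; C3 is remote and unaffected.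

**Compound list**

1 | prenyl bromide (1-bromo-3-methylbut-2-ene) | CC(C)=CCBr | starting material
2 | ethynylmagnesium bromide | C#C[Mg]Br | starting material
3 | 5-methylhex-4-en-1-yne | C#CCC=C(C)C | intermediate
4 | [(1E)-2,5-dimethylhexa-1,4-dien-1-yl]dimethylalumane | CC(C)=CC/C(C)=C/[Al](C)C | intermediate (not isolated)
5 | lithium butyl[(1E)-2,5-dimethylhexa-1,4-dien-1-yl]dimethylaluminate | [Li+].CCCC[Al-](C)(C)/C=C(\C)CC=C(C)C | intermediate (not isolated)
6 | (2E)-3,6-dimethylhepta-2,5-dien-1-ol | CC(C)=CC/C(C)=C/CO | intermediate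
7 | [(2S,3S)-3-methyl-3-(3-methylbut-2-en-1-yl)oxiran-2-yl]methanol | OC[C@@H]1O[C@@]1(C)CC=C(C)C | intermediate
8 | (2R,3S)-3-methyl-3-(3-methylbut-2-en-1-yl)oxirane-2-carbaldehyde | O=C[C@@H]1O[C@@]1(C)CC=C(C)C | intermediate
9 | 1-[(2S,3S)-3-methyl-3-(3-methylbut-2-en-1-yl)oxiran-2-yl]ethan-1-ol (carbinol epimers) | CC(O)[C@@H]1O[C@@]1(C)CC=C(C)C | intermediate
10 | 1-[(2R,3S)-3-methyl-3-(3-methylbut-2-en-1-yl)oxiran-2-yl]ethan-1-one | CC(=O)[C@@H]1O[C@@]1(C)CC=C(C)C | intermediate
11 | (2R)-2-acetyl-2,5-dimethylhex-4-enal | CC(=O)[C@](C)(CC=C(C)C)C=O | intermediate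
12 | methyl acetate | COC(C)=O | starting material
13 | lithium 1-methoxyethen-1-olate | [Li+].COC([O-])=C | intermediate (not isolated)
14 | methyl (4R)-4-acetyl-3-hydroxy-4,7-dimethyloct-6-enoate (C3 epimers) | COC(=O)CC(O)[C@@](C)(CC=C(C)C)C(C)=O | intermediate
15 | methyl (4S)-4-acetyl-4,7-dimethyl-3-oxooct-6-enoate | COC(=O)CC(=O)[C@@](C)(CC=C(C)C)C(C)=O | intermediate
16 | N-methoxy-N-methylbutanamide | CCCC(=O)N(C)OC | starting material
17 | dilithium dienolate of 15 (β-keto ester enolate and terminal methyl ketone enolate) | [Li+].[Li+].COC(=O)C=C([O-])[C@@](C)(CC=C(C)C)C([O-])=C | intermediate (not isolated)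
18 | dilithium salt of the tetrahedral adduct of 17 with 16 (N-methoxy-N-methyl hemiaminal alkoxide) | [Li+].[Li+].COC(=O)C=C([O-])[C@@](C)(CC=C(C)C)C(=O)CC([O-])(CCC)N(C)OC | intermediate (not isolated)
19 | methyl (4S)-4-methyl-4-(3-methylbut-2-en-1-yl)-3,5,7-trioxodecanoate | COC(=O)CC(=O)[C@@](C)(CC=C(C)C)C(=O)CC(=O)CCC | intermediate
20 | (4R)-2-butanoyl-3,5-dihydroxy-4-methyl-4-(3-methylbut-2-en-1-yl)cyclohexa-2,5-dien-1-one | CCCC(=O)C1=C(O)[C@](C)(CC=C(C)C)C(O)=CC1=O | intermediate
21 | 5-methoxyresorcinol (5-methoxybenzene-1,3-diol) | COc1cc(O)cc(O)c1 | starting material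
22 | butanoyl chloride | CCCC(Cl)=O | starting material
23 | 1-(2,4-dihydroxy-6-methoxyphenyl)butan-1-one | CCCC(=O)c1c(O)cc(O)cc1OC | intermediate
24 | 1-{3-[(dimethylamino)methyl]-2,4-dihydroxy-6-methoxyphenyl}butan-1-one | CCCC(=O)c1c(O)c(CN(C)C)c(O)cc1OC | intermediate
25 | 4-butanoyl-5-hydroxy-3-methoxy-6-methylidenecyclohexa-2,4-dien-1-one | CCCC(=O)C1=C(O)C(=C)C(=O)C=C1OC | intermediate (not isolated)
26 | (4R)-2-butanoyl-6-[(3-butanoyl-2,6-dihydroxy-4-methoxyphenyl)methyl]-3,5-dihydroxy-4-methyl-4-(3-methylbut-2-en-1-yl)cyclohexa-2,5-dien-1-one | CCCC(=O)C1=C(O)[C@](C)(CC=C(C)C)C(O)=C(Cc2c(O)cc(OC)c(C(=O)CCC)c2O)C1=O | target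

**Step count and risks**

Total steps: 14. Longest linear sequence: 12 (steps 1–11, then 14); the ring B branch is steps 12–13.

Steps most likely to fail:

Step 10. Ring closure of the methyl ketone enolate onto the ester before the acyl group is in place would give an achiral trione and erase the stereochemical information; sluggish or O-selective acyl transfer is the other danger. The fallback sets out from 15 and keeps the dianion but replaces acylation by an aldol addition, which is fast at −78 °C. Dienolate 17 is quenched with butanal to give methyl (4S)-7-hydroxy-4-methyl-4-(3-methylbut-2-en-1-yl)-3,5-dioxodecanoate F1 as a carbinol mixture, and Dess–Martin oxidation of the β-hydroxy ketone returns to the route at 19.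

Step 7. Loss of the formyl group from the keto aldehyde during quench or handling, or hydride shift competing with acyl shift, would destroy the 1,3-dicarbonyl pattern. The fallback sets out from 9 and moves a carbinol carbon instead of an acyl group, so that no 1,3-dicarbonyl compound is formed at this stage.
- Silylation (TBSCl, imidazole, DMF) gives tert-butyl(dimethyl){1-[(2S,3S)-3-methyl-3-(3-methylbut-2-en-1-yl)oxiran-2-yl]ethoxy}silane F2.
- The known epoxy silyl ether rearrangement with methylaluminium bis(4-bromo-2,6-di-tert-butylphenoxide) in CH2Cl2 at −78 °C should shift the siloxyethyl group anti to the opening C3–O bond and give (2S)-2-{1-[tert-butyl(dimethyl)silyl]oxyethyl}-2,5-dimethylhex-4-enal F3, with the same spatial arrangement at the quaternary carbon as 11.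
- Aldol addition of enolate 13 gives methyl (4R)-4-{1-[tert-butyl(dimethyl)silyl]oxyethyl}-3-hydroxy-4,7-dimethyloct-6-enoate F4.
- HF·pyridine removes the silyl group to give methyl (4S)-3-hydroxy-4-(1-hydroxyethyl)-4,7-dimethyloct-6-enoate F5.
- Excess Dess–Martin periodinane oxidises both carbinols, and the route is rejoined at 15.

Step 14. Self-condensation of the ring B quinone methide, or retro-Michael exchange of the bridge that leads to symmetrical dimers, would lower the yield of the mixed dimer. The fallback sets out from 20 and 23 and reverses the roles of the partners. Mannich reaction of 20 (aq. CH2O, Me2NH, EtOH) at C5, its only free carbon, gives (4R)-2-butanoyl-6-[(dimethylamino)methyl]-3,5-dihydroxy-4-methyl-4-(3-methylbut-2-en-1-yl)cyclohexa-2,5-dien-1-one F6. Heating F6 with 23 in 1,4-dioxane releases dimethylamine and forms (4S)-2-butanoyl-3-hydroxy-4-methyl-6-methylidene-4-(3-methylbut-2-en-1-yl)cyclohex-2-ene-1,5-dione F7, which is attacked by C3 of 23, the enolic carbon between its two hydroxyls, and the route is rejoined at 26.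

**Further compounds**

F1 | step 10 | methyl (4S)-7-hydroxy-4-methyl-4-(3-methylbut-2-en-1-yl)-3,5-dioxodecanoate | COC(=O)CC(=O)[C@@](C)(CC=C(C)C)C(=O)CC(O)CCC
F2 | step 7 | tert-butyl(dimethyl){1-[(2S,3S)-3-methyl-3-(3-methylbut-2-en-1-yl)oxiran-2-yl]ethoxy}silane | CC(O[Si](C)(C)C(C)(C)C)[C@@H]1O[C@@]1(C)CC=C(C)C
F3 | step 7 | (2S)-2-{1-[tert-butyl(dimethyl)silyl]oxyethyl}-2,5-dimethylhex-4-enal | CC(O[Si](C)(C)C(C)(C)C)[C@](C)(CC=C(C)C)C=O
F4 | step 7 | methyl (4R)-4-{1-[tert-butyl(dimethyl)silyl]oxyethyl}-3-hydroxy-4,7-dimethyloct-6-enoate | COC(=O)CC(O)[C@@](C)(CC=C(C)C)C(C)O[Si](C)(C)C(C)(C)C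
F5 | step 7 | methyl (4S)-3-hydroxy-4-(1-hydroxyethyl)-4,7-dimethyloct-6-enoate | COC(=O)CC(O)[C@@](C)(CC=C(C)C)C(C)O
F6 | step 14 | (4R)-2-butanoyl-6-[(dimethylamino)methyl]-3,5-dihydroxy-4-methyl-4-(3-methylbut-2-en-1-yl)cyclohexa-2,5-dien-1-one | CCCC(=O)C1=C(O)[C@](C)(CC=C(C)C)C(O)=C(CN(C)C)C1=O
F7 | step 14 | (4S)-2-butanoyl-3-hydroxy-4-methyl-6-methylidene-4-(3-methylbut-2-en-1-yl)cyclohex-2-ene-1,5-dione | CCCC(=O)C1=C(O)[C@](C)(CC=C(C)C)C(=O)C(=C)C1=O
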